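## Retrosynthetic overview

1. The last bond formed is C12–C13: a B-alkyl Suzuki coupling joins a C9-vinyl decalin triol to 3-bromobutenolide.
2. The C4 bis(hydroxymethyl) group comes from a 4-formyl decalin by Tollens condensation with formaldehyde. C17-OH comes from a C8 ester that is first equilibrated to the equatorial position.
3. Both rings form in one enantioselective radical polyene bicyclisation of an acyclic aldehyde–ene–dienoate. It folds chair–chair and runs head to tail, like the cyclisation of geranylgeranyl diphosphate to ent-copalyl diphosphate: ring A first (C4–C5), then ring B (C10–C9).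
4. The chain comes from a Z-selective Ando olefination of acrolein with a phosphonate alkylated by an E-homoallylic iodide. That iodide comes from 2,3-dihydrofuran by a cuprate 1,2-metallate rearrangement.

Assumption: labdane numbering is used in the explanations; the usual shielding model (the arylmethyl arm covers one enamine face) predicts that the (2R,5R) catalyst gives the ent series, and the mirror-image catalyst is the remedy if the sense is opposite; 2 and 9 are taken as catalogue chemicals.

## Route

Step 1
Reactants: 1 2,3-dihydrofuran; 2 2-(4-chlorobutyl)-1,3-dioxolane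
Product: 7 (3E)-8-(1,3-dioxolan-2-yl)-4-methyloct-3-en-1-ol, via 5-lithio-2,3-dihydrofuran 3 (not isolated), via 4-(1,3-dioxolan-2-yl)butyllithium 4 (not isolated), via mixed lithium cuprate 5 (not isolated), via alkenylcopper lithium alkoxide 6 (not isolated)
Conditions: 1, t-BuLi, THF, −78 → 0 °C; separately 2, Li metal, Et2O, 0 °C; 4 + CuBr·SMe2, Et2O/Me2S, −78 °C, add 3, warm to 20 °C; MeI, DMPU, −30 → 20 °C; aq NH4Cl
Reagents that add atoms: iodomethane C[I]
Why: Kocienski-type 1,2-metallate rearrangement, in which the alkyl group of 5 migrates from copper to the α-alkoxyalkenyl carbon with inversion and ring opening and alkenylcopper 6 is then methylated with retention, so the long chain ends trans and the methyl cis to the CH2CH2O arm, which fixes the E C5=C10 alkene.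

Step 2
Reactants: 7 (3E)-8-(1,3-dioxolan-2-yl)-4-methyloct-3-en-1-ol
Product: 8 2-[(5E)-8-iodo-5-methyloct-5-en-1-yl]-1,3-dioxolane
Conditions: I2, PPh3, imidazole, CH2Cl2, 0 °C
Reagents that add atoms: iodine [I][I]
Why: Appel iodination, an SN2 displacement of the alkoxyphosphonium ion under imidazole buffering that leaves the acetal and the alkene geometry untouched.

Step 3
Reactants: 8 2-[(5E)-8-iodo-5-methyloct-5-en-1-yl]-1,3-dioxolane; 9 ethyl 2-(diphenoxyphosphoryl)acetate
Product: 10 ethyl (5E)-2-(diphenoxyphosphoryl)-10-(1,3-dioxolan-2-yl)-6-methyldec-5-enoate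
Conditions: NaH, DMSO, 20 → 45 °C (1.5 equiv of 9)
Reagents that add atoms: none
Why: SN2 C-alkylation of the stabilised phosphonoacetate carbanion by a primary iodide, with excess 9 suppressing dialkylation; the new stereocentre is racemic and is erased in step 4.

Step 4
Reactants: 10 ethyl (5E)-2-(diphenoxyphosphoryl)-10-(1,3-dioxolan-2-yl)-6-methyldec-5-enoate; 11 acrolein
Product: 13 ethyl (2Z)-2-[(3E)-4-methyl-9-oxonon-3-en-1-yl]penta-2,4-dienoate, via dioxolane dienoate 12 (not isolated)
Conditions: NaH, THF, −78 °C; 11, −78 → 0 °C; then 2 M HCl, 20 °C, 3 h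
Reagents that add atoms: water O
Why: Ando variant of the Horner–Wadsworth–Emmons olefination, in which the electron-poor diaryl phosphonate makes the kinetic adduct collapse fast and puts CO2Et cis to the vinyl group (Z, about 9:1, minor isomer removed on silica), and the acid quench hydrolyses the dioxolane in the same flask.

Step 5
Reactants: 13 ethyl (2Z)-2-[(3E)-4-methyl-9-oxonon-3-en-1-yl]penta-2,4-dienoate
Product: 14 ethyl (1R,2R,4aR,5S,8aR)-1-ethenyl-5-formyl-8a-methyldecahydronaphthalene-2-carboxylate
Conditions: (2R,5R)-2-tert-butyl-3-methyl-5-(1-naphthylmethyl)imidazolidin-4-one·CF3CO2H (30 mol%), Ru(bpy)3(PF6)2 (2 mol%), DME (0.02 M), H2O (5 equiv), 450 nm LED, 0 °C, Ar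
Reagents that add atoms: none
Why: Proposed new method: 13 condenses with the amine to the E-enamine, which photoexcited Ru(bpy)3(PF6)2 (divalent ruthenium) oxidises by one electron to the 3π enaminyl radical cation; its electrophilic C4 attacks the electron-rich C5=C10 alkene 6-endo through a chair on the Re face left open by the naphthylmethyl arm (ring A, sets C4 and C5); the nucleophilic tertiary C10 radical then closes ring B by a polarity-matched 6-endo Giese addition to C9 of the dienoate (second chair, giving a trans ring fusion with axial C10 methyl and an equatorial vinyl because C11 is trans to C7 in the Z ester, while 5-exo attack at fully substituted C8 is blocked); the electrophilic C8 radical has no matched partner left, so the accumulated monovalent ruthenium complex reduces it to the ester enolate, which is protonated opposite the C10 methyl, making the step a redox-neutral isomerisation; the closest known reaction types are the organo-SOMO polyene cyclisation over alternating electron-rich and electron-poor olefins (stoichiometric divalent copper oxidant, arene terminator), the photoredox/enamine α-alkylation of aldehydes with olefins and the photoredox Giese reaction.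

Step 6
Reactants: 14 ethyl (1R,2R,4aR,5S,8aR)-1-ethenyl-5-formyl-8a-methyldecahydronaphthalene-2-carboxylate
Product: 17 ethyl (1R,2S,4aS,8aS)-1-ethenyl-5,5-bis(hydroxymethyl)-8a-methyldecahydronaphthalene-2-carboxylate, via equatorial ester aldehyde 15 (not isolated), via hydroxymethyl aldehyde 16 (not isolated)
Conditions: NaOEt (2 equiv), EtOH, 78 °C, Ar, 6 h; cool to 20 °C, (CH2O)n (10 equiv), 20 → 45 °C
Reagents that add atoms: formaldehyde (fed as paraformaldehyde) C=O
Why: Thermodynamic epimerisation through the ester enolate moves CO2Et from the axial site syn to the C10 methyl to the equatorial site (sets C8), and the Tollens condensation (aldol with formaldehyde at C4, then crossed Cannizzaro hydride transfer) turns C4 into the non-stereogenic C(CH2OH)2, while any 16 left over gives the same triol in step 7.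

Step 7
Reactants: 17 ethyl (1R,2S,4aS,8aS)-1-ethenyl-5,5-bis(hydroxymethyl)-8a-methyldecahydronaphthalene-2-carboxylate
Product: 18 (1R,2S,4aS,8aS)-1-ethenyl-2,5,5-tris(hydroxymethyl)-8a-methyldecahydronaphthalene
Conditions: LiAlH4 (3 equiv), THF, 0 → 20 °C; Fieser work-up; recrystallise
Reagents that add atoms: none
Why: LiAlH4 ester reduction leaves the isolated vinyl group and all stereocentres untouched, and recrystallisation of triol 18 raises the ee from the level set in step 5 to a single enantiomer.

Step 8
Reactants: 19 furan-2(5H)-one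
Product: 21 3-bromofuran-2(5H)-one, via trans-3,4-dibromolactone 20 (not isolated)
Conditions: Br2, CH2Cl2, 0 → 40 °C; then Et3N, 0 °C
Reagents that add atoms: bromine BrBr
Why: Anti addition of bromine to the enoate, then E1cB-type dehydrobromination (acidic α-H and β-bromide leave), so bromine stays on the α-carbon.

Step 9
Reactants: 18 (1R,2S,4aS,8aS)-1-ethenyl-2,5,5-tris(hydroxymethyl)-8a-methyldecahydronaphthalene; 21 3-bromofuran-2(5H)-one
Product: 23 3-{2-[(1R,2S,4aS,8aS)-2,5,5-tris(hydroxymethyl)-8a-methyldecahydronaphthalen-1-yl]ethyl}furan-2(5H)-one, via tetrakis-9-BBN adduct 22 (not isolated)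
Conditions: 9-BBN-H (4.5 equiv), THF, 0 → 40 °C; then 21 (1.5 equiv), PdCl2(dppf) (5 mol%), AsPh3 (10 mol%), 3 M aq K3PO4, DMF, 25 °C
Reagents that add atoms: none
Why: 9-BBN-H first masks the three hydroxyls as borinates and then adds anti-Markovnikov to the vinyl group, and the B-alkyl Suzuki–Miyaura coupling (oxidative addition of zerovalent palladium to the C–Br bond of 21, base-assisted alkyl transfer, reductive elimination) forms C12–C13 without touching a stereocentre, with aqueous work-up freeing the hydroxyls.

## Compound list

1 | 2,3-dihydrofuran | C1CC=CO1 | starting material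
2 | 2-(4-chlorobutyl)-1,3-dioxolane | ClCCCCC1OCCO1 | starting material
3 | 5-lithio-2,3-dihydrofuran | [Li]C1=CCCO1 | intermediate
4 | 4-(1,3-dioxolan-2-yl)butyllithium | [Li]CCCCC1OCCO1 | intermediate
5 | lithium [4-(1,3-dioxolan-2-yl)butyl](4,5-dihydrofuran-2-yl)cuprate | [Li+].O1CCC=C1[Cu-]CCCCC1OCCO1 | intermediate
6 | alkenylcopper lithium alkoxide (Cu cis to the CH2CH2OLi arm, alkyl chain trans) | [Li]OCC/C=C([Cu])/CCCCC1OCCO1 | intermediate
7 | (3E)-8-(1,3-dioxolan-2-yl)-4-methyloct-3-en-1-ol | OCC/C=C(C)/CCCCC1OCCO1 | intermediate
8 | 2-[(5E)-8-iodo-5-methyloct-5-en-1-yl]-1,3-dioxolane | ICC/C=C(C)/CCCCC1OCCO1 | intermediate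
9 | ethyl 2-(diphenoxyphosphoryl)acetate | CCOC(=O)CP(=O)(Oc1ccccc1)Oc1ccccc1 | starting material
10 | ethyl (5E)-2-(diphenoxyphosphoryl)-10-(1,3-dioxolan-2-yl)-6-methyldec-5-enoate (racemic at C2) | CCOC(=O)C(CC/C=C(C)/CCCCC1OCCO1)P(=O)(Oc1ccccc1)Oc1ccccc1 | intermediate
11 | acrolein | C=CC=O | starting material
12 | ethyl (2Z)-2-[(3E)-8-(1,3-dioxolan-2-yl)-4-methyloct-3-en-1-yl]penta-2,4-dienoate | C=C/C=C(/CC/C=C(C)/CCCCC1OCCO1)C(=O)OCC | intermediate
13 | ethyl (2Z)-2-[(3E)-4-methyl-9-oxonon-3-en-1-yl]penta-2,4-dienoate | C=C/C=C(/CC/C=C(C)/CCCCC=O)C(=O)OCC | intermediate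
14 | ethyl (1R,2R,4aR,5S,8aR)-1-ethenyl-5-formyl-8a-methyldecahydronaphthalene-2-carboxylate (trans-decalin, ent series; CHO and vinyl equatorial, CO2Et axial) | C[C@@]12CCC[C@H](C=O)[C@H]1CC[C@@H](C(=O)OCC)[C@H]2C=C | intermediate
15 | ethyl (1R,2S,4aR,5S,8aR)-1-ethenyl-5-formyl-8a-methyldecahydronaphthalene-2-carboxylate (CO2Et equatorial) | C[C@@]12CCC[C@H](C=O)[C@H]1CC[C@H](C(=O)OCC)[C@H]2C=C | intermediate
16 | ethyl (1R,2S,4aS,5R,8aS)-1-ethenyl-5-formyl-5-(hydroxymethyl)-8a-methyldecahydronaphthalene-2-carboxylate (CH2OH equatorial, CHO axial) | C[C@@]12CCC[C@@](CO)(C=O)[C@H]1CC[C@H](C(=O)OCC)[C@H]2C=C | intermediate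
17 | ethyl (1R,2S,4aS,8aS)-1-ethenyl-5,5-bis(hydroxymethyl)-8a-methyldecahydronaphthalene-2-carboxylate | C[C@@]12CCCC(CO)(CO)[C@H]1CC[C@H](C(=O)OCC)[C@H]2C=C | intermediate
18 | (1R,2S,4aS,8aS)-1-ethenyl-2,5,5-tris(hydroxymethyl)-8a-methyldecahydronaphthalene | C[C@@]12CCCC(CO)(CO)[C@H]1CC[C@H](CO)[C@H]2C=C | intermediate
19 | furan-2(5H)-one | O=C1OCC=C1 | starting material
20 | trans-3,4-dibromodihydrofuran-2(3H)-one (racemic, one enantiomer drawn) | O=C1OC[C@@H](Br)[C@@H]1Br | intermediate
21 | 3-bromofuran-2(5H)-one | O=C1OCC=C1Br | intermediate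
22 | B-alkyl-9-BBN of 18 with the three hydroxyls as O-9-BBN borinates | C[C@@]12CCCC(COB3C4CCCC3CCC4)(COB3C4CCCC3CCC4)[C@H]1CC[C@H](COB3C4CCCC3CCC4)[C@H]2CCB3C4CCCC3CCC4 | intermediate
23 | 3-{2-[(1R,2S,4aS,8aS)-2,5,5-tris(hydroxymethyl)-8a-methyldecahydronaphthalen-1-yl]ethyl}furan-2(5H)-one, i.e. (5S,8S,9R,10S)-17,18,19-trihydroxylabd-13-en-16,15-olide | C[C@@]12CCCC(CO)(CO)[C@H]1CC[C@H](CO)[C@H]2CCC1=CCOC1=O | target

## Step count and risks

Total step count: 9. Longest linear sequence: 8 (steps 1–7 and 9).

**Step 5.** This cascade is new.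
- Reductive quenching by the small enamine population may be slow.
- The dienoate could be triplet-sensitised and lose its Z geometry. Ru(bpy)3(PF6)2 was chosen for its low triplet energy for this reason.
- The C10 radical could add to the diene terminus of a second molecule, hence the 0.02 M dilution.
- The ee will probably be near 90% before the upgrade at 18.

The fallback sets out from 13 and comes back at 14. It leaves photoredox for the established oxidative organo-SOMO manifold and adds a halogen cap. It uses the same amine salt with Cu(OTf)2 (2.5 equiv), LiCl and CF3CO2Na in i-PrCN/DME, with slow addition of the oxidant. Divalent copper generates the enaminyl radical cation and both rings close as before. The C8 radical, which copper cannot oxidise, is capped by chlorine-atom transfer from CuCl2 formed in the flask, giving the tertiary α-chloro ester F1. Zn dust in AcOH/THF then removes chlorine through the zinc enolate and returns 14, mixed with 15, which step 6 accepts equally.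

**Step 9.** The bromobutenolide is labile to aqueous base. The three borinate groups also load the mixture with boron species that compete for base.

The fallback sets out from 18 (through 22) and comes back at 23. It replaces the base-mediated organoboron coupling with a base-free cross-electrophile coupling. Adduct 22 is iodinated with ICl/NaOAc in MeOH at 0 °C to give, after work-up, the primary iodide F2. F2 is kept cold and used at once to avoid ether closure by the C17 hydroxyl. It is then coupled with 21 under NiBr2(dme) (10 mol%), 4,4'-di-tert-butyl-2,2'-bipyridine and Mn powder in DMA at 25 °C. These conditions tolerate free alcohols and give 23 directly.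

**Step 6.** The free aldehyde must survive hot ethoxide. The crossed Cannizzaro step on a hindered axial aldehyde may also stall.

The fallback sets out from 14 and comes back at 17. It reverses the order of events, so that no aldehyde or formaldehyde is present when the ester is equilibrated. Compound 14 is hydroxymethylated with 37% aq CH2O and K2CO3 in MeOH/THF at 20 °C, giving the hydroxymethyl aldehyde F3 with the axial ester untouched. NaBH4 added at 0 °C reduces it to the diol ester F4. Only then is F4 heated with NaOEt in EtOH to move CO2Et to the equatorial position, which gives 17.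

## Further compounds

F1 | step 5 | 8-chloro derivative of 14 (labdane C8: Cl equatorial, CO2Et axial) | C[C@@]12CCC[C@H](C=O)[C@H]1CC[C@@](Cl)(C(=O)OCC)[C@H]2C=C
F2 | step 9 | 1-(2-iodoethyl) analogue of 18 (labdane 12-iodide, three free CH2OH groups) | C[C@@]12CCCC(CO)(CO)[C@H]1CC[C@H](CO)[C@H]2CCI
F3 | step 6 | C8 epimer of 16 (CO2Et axial; C4 with equatorial CH2OH and axial CHO) | C[C@@]12CCC[C@@](CO)(C=O)[C@H]1CC[C@@H](C(=O)OCC)[C@H]2C=C
F4 | step 6 | C8 epimer of 17 (CO2Et axial) | C[C@@]12CCCC(CO)(CO)[C@H]1CC[C@@H](C(=O)OCC)[C@H]2C=C
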